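The numbers of this flask belong to no real substance.

Take a flask of solid D stirred with E, and reckon what stands in it at the end of the run.

    L + E ⇌ L.E (K1 = 450 M⁻¹, k1 = 48 M⁻¹ s⁻¹)
    L → G (k2 = 0.024 s⁻¹)
    D ⇌ L, rate k3*(cs3 - [L]) while solid is left; crystals form when [L] > cs3 (cs3 = 0.15 mM, k3 = 0.036 s⁻¹)

D 5.0 × 10⁻⁴ M; E 2.00 equiv; time 25 s

- D is a solid; its amount is given per volume of the solution
- at the start none of D is in solution
- what has only dissolved of D counts as not reacted
- L means what is dissolved; the solid is not counted in it
- the reaction counts as stopped when no species that holds the D changes by six tenths of a point or more over the second half of the time
- run time (flask): 25 s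

* why nothing more happens at 25 s, or that something still does (for what has run out or reacted, a solid counts together with what of it has only dissolved) (forward and back rates have come level / it is still moving / all of D has reacted / E has run out first)
* part of the D that has turned into other species by 25 s (what has only dissolved does not count)
* L.E at 25 s, in percent of the D charged
* L at 25 s, in percent of the D charged
* amount of L.E if the flask were left three thousand times as long, in percent of the D charged

We begin with the plainest flask, in which D dissolves and nothing else happens. Here [L] climbs towards the solubility, which is 30.0% of the D charged, and with the rate constant 0.036 s⁻¹ it reaches 17.8% by 25 s. Solid stays in this flask through the run, since even at its full rate dissolving takes 27.0% of the charge in that time.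

Now we add the step to G. The solid feeds L in proportion to what [L] lacks of saturation, and L drains with 0.024 s⁻¹. Feed and drain balance at the solubility times 0.036/(0.036 + 0.024), which is 18.0% of the D charged. We call this the standing level of L: the [L] at which, with solid present, the feed equals the loss to G. [L] approaches it with the rate constant 0.0600 s⁻¹, so by 25 s this reckoning puts it at 14.0%.

Last comes the reversible step to L.E, pseudo-first-order while E stays near its charge, with 0.45, the equilibrium constant times [E] at the start, as the ratio of L.E to L at balance. Once L.E stands still it takes no net L, so the standing level is unchanged and L.E would sit at 8.10%. While L.E fills, though, it draws on L, and the forward half-life of 14 s is shorter than the run. So we commit to [L] under 14.0% and [L.E] under 6.30%, both still climbing at 25 s.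

The forecast said it is still moving, with 8.4% converted, L 11.9%, L.E 3.9% and 0% L.E in the long run, noting “Solid therefore remains throughout”. The simulation says it is still moving: 8.40% converted, L 11.9%, L.E 3.93%, with D at 79.7% and 0% L.E in the long run. In this flask [L] has reached 66.1% of the standing level, under the 14.0% we committed to, and L is still made 1.53 times faster than it is used up, each step taken net.

The same reckoning goes to the neighbour flask, which holds 1.3 × 10⁻⁴ M of D with the equivalents and the time unchanged. The dissolving is the same in molar terms, so against this smaller charge the standing level becomes 69.2%, and by 25 s the feed and drain, reckoned without L.E, give 53.8%. Solid is still present in that flask at 25.0 s, at 25.0%, so the feed has not stopped. Its [L] stands at 51.4%, under that 53.8%, with L.E at 4.41%.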